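**Retrosynthetic overview**

- The target is the (7R,8S)-erythro acetate: C7 is the benzylic CH(OAc) on ring A (3,4-dimethoxyphenyl) and C8 is the CH(CH3) bound through oxygen to C4′ of ring B (4-allyl-2,6-dimethoxyphenyl). No ring is formed in the route; both arenes are bought intact.
- C7–OAc bond: Mitsunobu displacement with acetic acid, with inversion at C7, on the threo-(7S,8S) alcohol.
- Key disconnection, C7–H bond: the threo alcohol comes from the racemic α-aryloxy ketone by asymmetric transfer hydrogenation with dynamic kinetic resolution. The feature used is that C8–H lies between the C7 carbonyl (conjugated to ring A) and the ether oxygen to ring B, so C8 is stereolabile and C7/C8 are set together from a racemate.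
- C8–O bond: Williamson coupling of 4-allyl-2,6-dimethoxyphenol with the α-bromoketone, which is made from 3′,4′-dimethoxypropiophenone by α-bromination.

Key step: step 3

Assumption: the dynamic reduction is taken to follow the polar Felkin–Anh (syn/threo) sense that α-oxygenated aryl ketones show with this outer-sphere catalyst class, so the acetate is introduced with inversion at C7.

**Route**

Step 1
Reactants: 1 1-(3,4-dimethoxyphenyl)propan-1-one
Product: 2 rac-2-bromo-1-(3,4-dimethoxyphenyl)propan-1-one
Conditions: CuBr2 (2.1 equiv), EtOAc/CHCl3 (1:1), reflux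
Reagents that add atoms: copper(II) bromide, Br[Cu]Br
Why: King–Ostrum α-bromination, in which CuBr2 brominates the enol of the aryl ketone at C8 and spares the electron-rich veratryl ring that Br2 could attack; the new centre is racemic, which the route accepts.

Step 2
Reactants: 2 rac-2-bromo-1-(3,4-dimethoxyphenyl)propan-1-one; 3 4-allyl-2,6-dimethoxyphenol
Product: 4 rac-2-(4-allyl-2,6-dimethoxyphenoxy)-1-(3,4-dimethoxyphenyl)propan-1-one
Conditions: K2CO3 (1.5 equiv), acetone, reflux
Reagents that add atoms: none
Why: Williamson etherification, in which the phenoxide of 3 displaces the carbonyl-activated secondary bromide by SN2, the standard entry to 8-O-4′ ketones also for 2,6-dimethoxyphenols; C8 stays racemic by design.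

Step 3
Reactants: 4 rac-2-(4-allyl-2,6-dimethoxyphenoxy)-1-(3,4-dimethoxyphenyl)propan-1-one
Product: 6 (1S,2S)-2-(4-allyl-2,6-dimethoxyphenoxy)-1-(3,4-dimethoxyphenyl)propan-1-ol, via (S)-ketone 5 (not isolated)
Conditions: RuCl[(R,R)-TsDPEN](p-cymene) (2 mol %), HCO2H/Et3N (1:5 molar, 3 equiv HCO2H), DBU (0.2 equiv), DMF, 40 °C
Reagents that add atoms: none
Why: Noyori–Ikariya asymmetric transfer hydrogenation run as a dynamic kinetic resolution: the Ru–H/N–H species formed from the (R,R)-TsDPEN complex and formate passes H−/H+ to the C7 carbonyl through the outer-sphere six-membered transition state, while C8–H exchanges through the enol(ate) in the amine-rich medium, so that the (R)-ketone is converted into (S)-ketone 5 as 5 is consumed. The closest known reaction type is the transfer hydrogenation with dynamic kinetic resolution of racemic benzoins and of α-alkoxy β-keto esters, which gives the syn (threo) 1,2-dioxygenated products; no ring is closed. C7 is set by the catalyst: the aryl ring of the ketone lies against the p-cymene ligand, so the (R,R) complex should give the 7S carbinol, the spatial counterpart of (R)-1-phenylethanol. C8 is set by selection between the two equilibrating ketone enantiomers: on the face dictated by the catalyst only (S)-ketone 5 can hold its C8–OAr bond anti to the incoming hydride with H rather than CH3 next to ring A (polar Felkin–Anh), which should lead to the threo (7S,8S) isomer. The step needs enolisation faster than reduction of the mismatched enantiomer, which the double activation of C8–H and the amine-rich HCO2H/Et3N ratio with DBU should secure, and it needs C=O over C=C chemoselectivity, which holds because the coordinatively saturated hydride does not bind the isolated allyl group.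

Step 4
Reactants: 6 (1S,2S)-2-(4-allyl-2,6-dimethoxyphenoxy)-1-(3,4-dimethoxyphenyl)propan-1-ol
Product: 8 (1R,2S)-2-(4-allyl-2,6-dimethoxyphenoxy)-1-(3,4-dimethoxyphenyl)propyl acetate (maceneolignan H), via alkoxyphosphonium acetate 7 (not isolated)
Conditions: PPh3 (1.5 equiv), DIAD (1.5 equiv), AcOH (2 equiv), toluene, −20 °C → rt
Reagents that add atoms: acetic acid, CC(=O)O
Why: Mitsunobu esterification, in which acetate displaces the alkoxyphosphonium group of 7 by SN2 with inversion at C7 (7S → 7R) while C8 is untouched, so threo becomes erythro and the acetate is installed in the same operation; the β-aryloxy group and the non-polar solvent at low temperature disfavour ionisation of the benzylic C–O bond.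

**Compound list**

1 | 1-(3,4-dimethoxyphenyl)propan-1-one (3′,4′-dimethoxypropiophenone) | CCC(=O)c1ccc(OC)c(OC)c1 | starting material
2 | rac-2-bromo-1-(3,4-dimethoxyphenyl)propan-1-one | CC(Br)C(=O)c1ccc(OC)c(OC)c1 | intermediate
3 | 4-allyl-2,6-dimethoxyphenol (methoxyeugenol) | C=CCc1cc(OC)c(O)c(OC)c1 | starting material
4 | rac-2-(4-allyl-2,6-dimethoxyphenoxy)-1-(3,4-dimethoxyphenyl)propan-1-one | C=CCc1cc(OC)c(OC(C)C(=O)c2ccc(OC)c(OC)c2)c(OC)c1 | intermediate
5 | (S)-2-(4-allyl-2,6-dimethoxyphenoxy)-1-(3,4-dimethoxyphenyl)propan-1-one, fast-reacting enantiomer replenished in the flask in step 3 | C=CCc1cc(OC)c(O[C@@H](C)C(=O)c2ccc(OC)c(OC)c2)c(OC)c1 | intermediate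
6 | (1S,2S)-2-(4-allyl-2,6-dimethoxyphenoxy)-1-(3,4-dimethoxyphenyl)propan-1-ol (threo) | C=CCc1cc(OC)c(O[C@@H](C)[C@@H](O)c2ccc(OC)c(OC)c2)c(OC)c1 | intermediate
7 | [(1S,2S)-2-(4-allyl-2,6-dimethoxyphenoxy)-1-(3,4-dimethoxyphenyl)propoxy]triphenylphosphonium acetate, formed in the flask in step 4 | C=CCc1cc(OC)c(O[C@@H](C)[C@@H](O[P+](c2ccccc2)(c2ccccc2)c2ccccc2)c2ccc(OC)c(OC)c2)c(OC)c1.CC(=O)[O-] | intermediate
8 | (1R,2S)-2-(4-allyl-2,6-dimethoxyphenoxy)-1-(3,4-dimethoxyphenyl)propyl acetate (maceneolignan H, erythro) | C=CCc1cc(OC)c(O[C@@H](C)[C@H](OC(C)=O)c2ccc(OC)c(OC)c2)c(OC)c1 | target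

**Step count**

Total steps: 4. Longest linear sequence: 4 (1 → 2 → 4 → 6 → 8); phenol 3 enters in step 2.

**Steps most likely to fail**

1. Step 3 (key step). Epimerisation at C8 may be slower than hydride transfer, so that the process degrades to a kinetic resolution, or the discrimination between the two ketone enantiomers on the catalyst may be weak and lower the threo preference. The fallback fixes C8 from the chiral pool and sets out from phenol 3. Mitsunobu etherification of 3 with methyl (R)-lactate (PPh3, DIAD, THF, 0 °C → rt, inversion) should give methyl (S)-2-(4-allyl-2,6-dimethoxyphenoxy)propanoate F1. Treatment with MeNH(OMe)·HCl and i-PrMgCl (THF, −20 °C) should give (S)-2-(4-allyl-2,6-dimethoxyphenoxy)-N-methoxy-N-methylpropanamide F2. Addition of 3,4-dimethoxyphenylmagnesium bromide (THF, −20 → 0 °C, cold acidic quench) should give the (S)-ketone as an isolated single enantiomer, so the fallback comes back to the route at compound 5. Compound 5 is then reduced with the same (R,R) catalyst in the non-epimerising HCO2H/Et3N 5:2 mixture to 6, with C7 under catalyst control and no dynamic behaviour required.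

2. Step 4. The alkoxyphosphonium group on the electron-rich benzylic C7 may ionise before acetate attacks, which would give partial retention, or it may undergo elimination towards the enol ether. Retention would give the threo acetate, a diastereomer, so it would cost material but not enantiomeric purity. The fallback inverts C7 by oxidation and chelation-controlled reduction and sets out from 6. Dess–Martin periodinane with NaHCO3 (CH2Cl2, 0 °C) should return the enantioenriched (S)-ketone 5. Zn(BH4)2 (Et2O, −30 °C) should then deliver hydride to the zinc chelate of the carbonyl and ether oxygens from the side of the C8 hydrogen and give (1R,2S)-2-(4-allyl-2,6-dimethoxyphenoxy)-1-(3,4-dimethoxyphenyl)propan-1-ol F3, the erythro alcohol. Acetylation (Ac2O, pyridine, DMAP, CH2Cl2, 0 °C) with retention comes back to the route at compound 8.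

3. Step 2. The hindered, basic 2,6-dimethoxyphenoxide may dehydrobrominate the secondary α-bromoketone instead of substituting it. The fallback forms the C8–O bond on an ester and the C7–aryl bond afterwards by acyl substitution, and sets out from phenol 3. Alkylation with ethyl 2-bromopropanoate (Cs2CO3, DMF, rt) should give ethyl rac-2-(4-allyl-2,6-dimethoxyphenoxy)propanoate F4. MeNH(OMe)·HCl and i-PrMgCl (THF, −20 °C) should give rac-2-(4-allyl-2,6-dimethoxyphenoxy)-N-methoxy-N-methylpropanamide F5. 3,4-Dimethoxyphenylmagnesium bromide (THF, 0 °C) should then give the racemic ketone, so the fallback comes back to the route at compound 4 and the key step is kept.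

**Further compounds**

F1 | step 3 | methyl (S)-2-(4-allyl-2,6-dimethoxyphenoxy)propanoate | C=CCc1cc(OC)c(O[C@@H](C)C(=O)OC)c(OC)c1
F2 | step 3 | (S)-2-(4-allyl-2,6-dimethoxyphenoxy)-N-methoxy-N-methylpropanamide | C=CCc1cc(OC)c(O[C@@H](C)C(=O)N(C)OC)c(OC)c1
F3 | step 4 | (1R,2S)-2-(4-allyl-2,6-dimethoxyphenoxy)-1-(3,4-dimethoxyphenyl)propan-1-ol | C=CCc1cc(OC)c(O[C@@H](C)[C@H](O)c2ccc(OC)c(OC)c2)c(OC)c1
F4 | step 2 | ethyl rac-2-(4-allyl-2,6-dimethoxyphenoxy)propanoate | C=CCc1cc(OC)c(OC(C)C(=O)OCC)c(OC)c1
F5 | step 2 | rac-2-(4-allyl-2,6-dimethoxyphenoxy)-N-methoxy-N-methylpropanamide | C=CCc1cc(OC)c(OC(C)C(=O)N(C)OC)c(OC)c1
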